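The earlier runs and the new flask were computed with made-up constants; scatter was added.

Slowness was my way in: after 40.0 min Friday's run still held 62.2 % of its electrophile, so I reckoned with mean amounts and solved nothing.

| setting | Friday's | Saturday's | Monday's | flask |
|---|---|---|---|---|
| electrophile | 0.94 M | 0.94 M | 1.4 M | 0.94 M |
| nucleophile | 1.8 equiv | 1.8 equiv | 1.8 equiv | 1.80 equiv |
| protic impurity | 0.047 M | 0.071 M | 0.094 M | 0.0940 M |
| remark | run made earlier | run made earlier | run made earlier |  |
| time |  |  |  | 40 min |

| run | time / min | electrophile / % | product / % |
|---|---|---|---|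
| Friday's | 6.00 | 92.8 | 6.6 |
| Friday's | 12.0 | 85.8 | 10.3 |
| Friday's | 15.0 | 83.0 | 11.0 |
| Friday's | 25.0 | 73.8 | 18.8 |
| Friday's | 30.0 | 69.5 | 20.8 |
| Friday's | 40.0 | 62.2 | 27.0 |
| Saturday's | 6.00 | 92.0 | 3.5 |
| Saturday's | 12.0 | 84.3 | 11.4 |
| Saturday's | 15.0 | 82.4 | 10.1 |
| Saturday's | 25.0 | 72.2 | 16.5 |
| Saturday's | 30.0 | 70.3 | 20.1 |
| Saturday's | 40.0 | 65.1 | 26.0 |
| Monday's | 8.00 | 85.8 | 11.1 |
| Monday's | 15.0 | 74.2 | 14.2 |
| Monday's | 25.0 | 62.8 | 24.5 |
| Monday's | 30.0 | 59.1 | 27.3 |
| Monday's | 40.0 | 53.0 | 33.3 |

(each reading ± 1 percentage point)

- a species is counted by the electrophile in it: one idle adduct counts as two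
- amounts and yields of product count idle adduct too
- what may be going on: electrophile + product <-> idle adduct; nucleophile + protic impurity -> quenched reagent; electrophile + nucleophile -> acid set free + product; nucleophile + acid set free <-> protonated nucleophile
- in an amount of product, one idle adduct counts as one product
- what has gone from electrophile into another species counts as reacted, even if it can come back
- the earlier runs do not show how much of nucleophile is bound; that part of a forecast is a guess

1. part of the electrophile that has reacted at 40 min
2. share of the unused nucleophile that is free and not bound as protonated nucleophile, at 40 min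

I took the mean electrophile fraction between the charge and the last reading. Nucleophile, in fractions of the electrophile charged, was its equivalents less the impurity less half the product yield. Dividing the yield by time, both means and the electrophile charge gave 9.14 × 10⁻⁵ M⁻¹ s⁻¹ on Friday and 8.27 × 10⁻⁵ M⁻¹ s⁻¹ on Monday. I carried their mean 8.70 × 10⁻⁵ M⁻¹ s⁻¹, the rate constant of the main step.

With Friday's means as a first pass, the flask's yield came to 24.9 %. The part missing from electrophile plus product is the idle adduct, counted once. Friday's and Saturday's averaged 9.85 %, so conversion stood near 34.8 %.

That gap was the weak link, a difference of readings that left Monday out. So I read the adduct constant from all three last readings, as adduct over electrophile, free product and charge, and got 0.978 M⁻¹. In the flask this gave an adduct of 9.34 % and a conversion of 34.3 %. The runs do not show binding, but with all acid bound the free share would be 82.8 %.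

The forecast stood a little above my conversion, at 35.3 % (33 % to 37.5 %), with a free share of 87 % (81 % to 98 %), saying “the runs barely discriminate”. The flask gave 35.9 % reacted and 83.0 % free.

    electrophile + product ⇌ idle adduct, settled at all times (K = 1.20 M⁻¹)
    nucleophile + protic impurity → quenched reagent (k = 0.00310 M⁻¹ s⁻¹)
    electrophile + nucleophile → acid set free + product (k = 9.80 × 10⁻⁵ M⁻¹ s⁻¹)
    nucleophile + acid set free ⇌ protonated nucleophile, settled at all times (K = 30.0 M⁻¹)

In the flask, nearly all the unbound-or-bound acid stood as protonated nucleophile, 0.231 M against 0.00681 M. The neighbour flask had 0.56 M of electrophile, so its impurity came to 0.168 equiv. Taking its simulated electrophile of 77.1 % and subtracting half its own yield from the nucleophile, the carried constant gave a yield of 16.1 %, and the adduct constant a conversion of 20.9 %. The neighbour flask held 17.1 % product, and 22.9 % of its electrophile had reacted.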